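**Retrosynthetic overview**

- The plan rests on ring A (C4a, C5, C6, C7, C8, C8a): a hexasubstituted benzene with oxygen at C5, C6, C7 and C8a and carbon at C8 and C4a, whose C8a and C4a are spanned by O1–C2–C3–C4 of ring C, the tether of a 1,7-diyne.
- Rings A and C are formed together by a [2+2+2] cyclotrimerisation (C4a–C8a, C5–C6, C7–C8) of diyne 28 (O1-alkynyl ether and C4 alkoxy ynone termini) with methoxyethynyl boronate 35; Bpin masks 7-OH, O-tBu masks 5-OH, and ring B comes from salicylaldehyde.
- C4–C4a: tert-butoxyethynyllithium (from tert-butyl vinyl ether through tert-butoxyethyne 25) adds to aldehyde 20, then oxidation. The acyl carbon is carried as a silyl-protected CH2OH, because the KH and n-BuLi of the ynol ether chemistry rule out an ester or amide at that stage.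
- O1–C8a and C8–C1'': the C2 hydroxyl is converted with trichloroethylene into a dichlorovinyl ether, then into a lithium alkynyl ether that is alkylated with prenyl bromide. C2–C3 and both stereocentres come from an anti glycolate aldol of an oxazolidinone imide with 2-(MOM-oxy)benzaldehyde.
- End game: boronate to phenol, then acid removes the tert-butyl and both MOM groups. The C6/C7 alkyne comes from chloroacetaldehyde dimethyl acetal through methoxyethyne 31.

Key step: step 18

Assumption: the N-(alkoxyacetyl)oxazolidinone 8 behaves in the Mg-catalysed aldol as N-propionyl imides do (anti adduct from the chelated Z-enolate, aldehyde on the face remote from the benzyl group), so the (S)-auxiliary gives the (2R,3R)-adduct; if the facial sense is the opposite, the (R)-auxiliary is used with no other change.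

**Route**

Step 1
Reactants: 1 salicylaldehyde
Product: 2 2-(methoxymethoxy)benzaldehyde
Conditions: MOMCl, iPr2NEt, CH2Cl2, 0 °C → rt
Reagents that add atoms: chloromethyl methyl ether (MOMCl), COCCl
Why: O-alkylation of the phenol (MOM acetal formation) should mask the 2'-hydroxyl as an acid-labile group and leave the aldehyde untouched.

Step 2
Reactants: 3 methyl glycolate
Product: 4 methyl 2-(methoxymethoxy)acetate
Conditions: MOMCl, iPr2NEt, CH2Cl2, 0 °C → rt
Reagents that add atoms: chloromethyl methyl ether (MOMCl), COCCl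
Why: Base-mediated O-alkylation of the primary hydroxyl (MOM acetal formation) installs the future 3-O protecting group before any C–C bond is made.

Step 3
Reactants: 4 methyl 2-(methoxymethoxy)acetate
Product: 5 2-(methoxymethoxy)acetic acid
Conditions: LiOH, THF/H2O, 0 °C → rt; 1 M HCl to pH 3, 0 °C
Reagents that add atoms: lithium hydroxide, [Li+].[OH-]
Why: Ester saponification; the MOM acetal is stable to base and should survive the brief, cold acidification.

Step 4
Reactants: 5 2-(methoxymethoxy)acetic acid; 6 (S)-4-benzyl-1,3-oxazolidin-2-one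
Product: 8 (S)-4-benzyl-3-[2-(methoxymethoxy)acetyl]-1,3-oxazolidin-2-one, via mixed pivalic anhydride 7 (not isolated)
Conditions: PivCl, Et3N, THF, −20 °C; then LiCl, 6, −20 °C → rt
Reagents that add atoms: none
Why: N-acylation of the oxazolidinone through the mixed anhydride (LiCl/Et3N protocol); the nucleophile should attack the unhindered glycolyl carbonyl and not the pivaloyl carbonyl.

Step 5
Reactants: 8 (S)-4-benzyl-3-[2-(methoxymethoxy)acetyl]-1,3-oxazolidin-2-one; 2 2-(methoxymethoxy)benzaldehyde
Product: 10 (S)-4-benzyl-3-[(2R,3R)-3-hydroxy-2-(methoxymethoxy)-3-[2-(methoxymethoxy)phenyl]propanoyl]-1,3-oxazolidin-2-one, via O-trimethylsilyl aldol adduct 9 (not isolated)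
Conditions: MgCl2 (20 mol%), Et3N, TMSCl, EtOAc, rt; then citric acid, MeOH, rt
Reagents that add atoms: none
Why: Mg-catalysed direct anti-aldol of an N-acyloxazolidinone (Evans-type) with a non-enolisable aryl aldehyde: soft enolisation gives the chelated Z-enolate and silylation turns the catalyst over; the benzyl group of the auxiliary sets the oxygen-bearing carbon that becomes C3, and the boat-type transition state sets the anti-related carbinol carbon that becomes C2.

Step 6
Reactants: 10 aldol adduct
Product: 11 (1R,2S)-2-(methoxymethoxy)-1-[2-(methoxymethoxy)phenyl]propane-1,3-diol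
Conditions: LiBH4, THF, H2O (1 equiv), 0 °C
Reagents that add atoms: none
Why: Reductive cleavage of the imide by hydride attack at the exocyclic carbonyl releases the auxiliary and gives the primary alcohol without touching either stereocentre, and it removes the carbonyl that would allow retro-aldol at a later basic stage.

Step 7
Reactants: 11 diol
Product: 12 (1R,2S)-2-(methoxymethoxy)-1-[2-(methoxymethoxy)phenyl]-3-[(triisopropylsilyl)oxy]propan-1-ol
Conditions: TIPSCl, imidazole, CH2Cl2, 0 °C → rt
Reagents that add atoms: triisopropylsilyl chloride (TIPSCl), CC(C)[Si](Cl)(C(C)C)C(C)C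
Why: Selective silylation of the primary hydroxyl by the bulky silyl chloride leaves the hindered benzylic hydroxyl free, and the TIPS group is the silyl ether least prone to O-to-O migration in the next step.

Step 8
Reactants: 12 TIPS ether alcohol; 13 trichloroethylene
Product: 15 {[(2S,3R)-3-{[(E)-1,2-dichloroethenyl]oxy}-2-(methoxymethoxy)-3-[2-(methoxymethoxy)phenyl]propyl]oxy}triisopropylsilane, via dichloroacetylene 14 (not isolated)
Conditions: KH, THF, 0 °C → rt; then 13, −50 °C → rt
Reagents that add atoms: none
Why: Dichlorovinyl ether synthesis by anti addition of the potassium alkoxide to dichloroacetylene generated in the flask from trichloroethylene; the C–O bond at the stereocentre is not broken, so configuration is retained.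

Step 9
Reactants: 15 dichlorovinyl ether; 16 prenyl bromide
Product: 18 triisopropyl{[(2S,3R)-2-(methoxymethoxy)-3-[2-(methoxymethoxy)phenyl]-3-[(5-methylhex-4-en-1-yn-1-yl)oxy]propyl]oxy}silane, via lithium alkynyl ether 17 (not isolated)
Conditions: n-BuLi (2.3 equiv), THF, −78 → −40 °C; then 16, DMPU, −78 → 0 °C
Reagents that add atoms: none
Why: Dehydrochlorination and Li–Cl exchange with n-BuLi should give the lithium alkoxyacetylide, and its C-alkylation (SN2 at the primary allylic carbon of prenyl bromide) forms the C8–C1'' bond of the target.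

Step 10
Reactants: 18 silyl-protected ynol ether
Product: 19 (2S,3R)-2-(methoxymethoxy)-3-[2-(methoxymethoxy)phenyl]-3-[(5-methylhex-4-en-1-yn-1-yl)oxy]propan-1-ol
Conditions: TBAF, THF, 0 °C → rt
Reagents that add atoms: none
Why: Fluoride-mediated desilylation; the ynol ether, the skipped enyne and both MOM acetals tolerate fluoride and mild base but would not tolerate acid.

Step 11
Reactants: 19 primary alcohol
Product: 20 (2R,3R)-2-(methoxymethoxy)-3-[2-(methoxymethoxy)phenyl]-3-[(5-methylhex-4-en-1-yn-1-yl)oxy]propanal
Conditions: Dess–Martin periodinane, pyridine, CH2Cl2, 0 °C; used crude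
Reagents that add atoms: none
Why: Dess–Martin oxidation under pyridine buffering is mild enough to spare the ynol ether and to avoid epimerisation or β-elimination of the α-alkoxy aldehyde.

Step 12
Reactants: 21 tert-butyl vinyl ether
Product: 23 (Z)-1-bromo-2-tert-butoxyethene, via 1,2-dibromoethyl tert-butyl ether 22 (not isolated)
Conditions: Br2, pentane, −78 °C; then Et3N (2 equiv), −78 °C → reflux; filtration, distillation at reduced pressure
Reagents that add atoms: bromine, BrBr
Why: Bromine addition across the enol ether followed by amine-mediated dehydrobromination of the α-bromo ether is the classical route to 2-bromovinyl ethers; the low temperature and immediate trapping by the amine should keep the tert-butyl group from being lost, and either alkene isomer would serve in the next step.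

Step 13
Reactants: 23 (Z)-1-bromo-2-tert-butoxyethene
Product: 25 tert-butoxyethyne, via sodium tert-butoxyacetylide 24 (not isolated)
Conditions: NaNH2 (2.2 equiv), liq. NH3, −33 °C; NH3 evaporated; cold brine, −20 °C; pentane extraction, distillation at reduced pressure below 30 °C, stored cold
Reagents that add atoms: none
Why: Amide-mediated anti-dehydrobromination of the 2-bromovinyl ether gives the alkoxyethyne, held as its sodium acetylide until the aqueous quench; this is the established preparation of tert-alkoxyethynes and involves no acid or heat that would trigger the retro-ene loss of isobutene.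

Step 14
Reactants: 20 aldehyde; 25 tert-butoxyethyne
Product: 27 (4S,5R)-1-tert-butoxy-4-(methoxymethoxy)-5-[2-(methoxymethoxy)phenyl]-5-[(5-methylhex-4-en-1-yn-1-yl)oxy]pent-1-yn-3-ol (both C3 epimers), via tert-butoxyethynyllithium 26 (not isolated)
Conditions: 25 (1.3 equiv), n-BuLi (1.25 equiv), THF, −78 °C; then 20, −78 °C; pH 7 phosphate buffer
Reagents that add atoms: none
Why: 1,2-Addition of a lithium alkoxyacetylide to the aldehyde forms the C4–C4a bond; the new carbinol centre is oxidised away in the next step, so its configuration is irrelevant.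

Step 15
Reactants: 27 propargylic alcohol
Product: 28 (4R,5R)-1-tert-butoxy-4-(methoxymethoxy)-5-[2-(methoxymethoxy)phenyl]-5-[(5-methylhex-4-en-1-yn-1-yl)oxy]pent-1-yn-3-one
Conditions: activated MnO2, CH2Cl2, 0 °C → rt; filtered through Celite, used at once
Reagents that add atoms: none
Why: Heterogeneous MnO2 oxidation of a propargylic alcohol proceeds under neutral conditions, which should avoid the acid-triggered Meyer–Schuster rearrangement of the γ-alkoxy propargylic alcohol and epimerisation next to the new ketone.

Step 16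
Reactants: 29 chloroacetaldehyde dimethyl acetal (2-chloro-1,1-dimethoxyethane)
Product: 31 methoxyethyne, via sodium methoxyacetylide 30 (not isolated)
Conditions: NaNH2 (3.2 equiv), liq. NH3, −33 °C; NH3 evaporated; cold sat. aq. NaCl, −70 °C → rt; product distilled into a −78 °C trap and kept as a cold Et2O solution
Reagents that add atoms: none
Why: Threefold action of sodium amide on the chloroacetal (loss of methanol, loss of HCl, deprotonation of the alkyne) is the classical preparation of alkoxyethynes; the sodium acetylide is protonated on the aqueous quench and the volatile alkyne is collected cold.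

Step 17
Reactants: 31 methoxyethyne; 32 2-isopropoxy-4,4,5,5-tetramethyl-1,3,2-dioxaborolane
Product: 35 2-(methoxyethynyl)-4,4,5,5-tetramethyl-1,3,2-dioxaborolane, via methoxyethynyllithium 33 (not isolated), via lithium alkynylborate 34 (not isolated)
Conditions: n-BuLi (1.0 equiv), Et2O, −78 °C; then 32, −78 °C; then HCl·Et2O (1 equiv), −78 °C → rt; filtration, distillation
Reagents that add atoms: none
Why: Borylation of an alkynyllithium with an alkoxyboronate followed by anhydrous acid collapse of the ate complex is the standard route to alkynyl pinacolboronates and should apply to the lithium alkoxyacetylide.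

Step 18
Reactants: 28 diyne; 35 2-(methoxyethynyl)-4,4,5,5-tetramethyl-1,3,2-dioxaborolane
Product: 36 (2R,3R)-5-tert-butoxy-6-methoxy-3-(methoxymethoxy)-2-[2-(methoxymethoxy)phenyl]-8-(3-methylbut-2-en-1-yl)-7-(4,4,5,5-tetramethyl-1,3,2-dioxaborolan-2-yl)-2,3-dihydro-4H-chromen-4-one
Conditions: [Rh(cod)2]BF4/rac-BINAP (10 mol%, H2 pre-activation), 35 (3 equiv), CH2Cl2, 0 °C → rt, 28 added over 4 h
Reagents that add atoms: none
Why: Proposed new method: a cationic Rh(I)–bisphosphine complex should bind the two tethered alkynes of 28 and couple them oxidatively at their inner carbons (C8a of the electron-rich ynol ether and C4a of the electron-poor alkoxy ynone, a polarity-matched pair), giving a rhodacyclopentadiene fused to the new six-membered ring C; insertion of 35 into a Rh–C bond and reductive elimination then form C5–C6 and C7–C8 and complete ring A as the benzene ring. The closest known reaction types are Rh-, Ru- and Co-catalysed [2+2+2] cyclotrimerisations of tethered 1,6- and 1,7-diynes with alkynylboronates and, separately, with ynol ethers or ynamides; the union of an O-alkynyl ether terminus, an alkoxy ynone terminus and a donor-substituted alkynylboronate in one event is without precedent. Ring C is therefore closed by metal-templated alkyne–alkyne coupling across the O1–C2–C3–C4 tether, and ring A by the [2+2+2] annulation itself. No stereocentre is formed: the C2/C3 pair sits in the tether, is not touched by the neutral conditions and should be carried through unchanged. The step needs cross- over homo-cyclotrimerisation, which the intramolecular first coupling, the excess of 35 and the slow addition of 28 should secure, and it needs 35 to enter with its methoxy carbon bonded to C5: the large pinacolboryl group should settle beside the C8 methylene and away from the C5 tert-butoxy group, which is already pressed by the C4 carbonyl. A catalyst that turns over at room temperature is required because both ynol ethers are heat-labile (retro-ene loss of isobutene from the tert-butyl ether, sigmatropic shift of the benzylic alkynyl ether).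

Step 19
Reactants: 36 aryl boronate
Product: 37 (2R,3R)-5-tert-butoxy-7-hydroxy-6-methoxy-3-(methoxymethoxy)-2-[2-(methoxymethoxy)phenyl]-8-(3-methylbut-2-en-1-yl)-2,3-dihydro-4H-chromen-4-one
Conditions: 30% H2O2, NaHCO3, THF/H2O, 0 °C → rt; Na2S2O3
Reagents that add atoms: hydrogen peroxide, OO
Why: Oxidation of the aryl boronate (1,2-shift of the aryl group from boron to oxygen, then hydrolysis) under bicarbonate buffering should reveal the 7-hydroxyl without epoxidising the prenyl alkene or opening the base-sensitive chromanone.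

Step 20
Reactants: 37 protected flavanonol
Product: 38 floranol, (2R,3R)-3,5,7-trihydroxy-2-(2-hydroxyphenyl)-6-methoxy-8-(3-methylbut-2-en-1-yl)-2,3-dihydro-4H-chromen-4-one
Conditions: 3 M HCl, MeOH, 40 °C
Reagents that add atoms: none
Why: Acid-mediated global deprotection (SN1 cleavage of the aryl tert-butyl ether and methanolysis of both MOM acetals) should give the target, whose 2,3-trans arrangement is the thermodynamically preferred one and is not endangered by the conditions.

**Compound list**

1 | salicylaldehyde | O=Cc1ccccc1O | starting material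
2 | 2-(methoxymethoxy)benzaldehyde | COCOc1ccccc1C=O | intermediate
3 | methyl glycolate | COC(=O)CO | starting material
4 | methyl 2-(methoxymethoxy)acetate | COCOCC(=O)OC | intermediate
5 | 2-(methoxymethoxy)acetic acid | COCOCC(=O)O | intermediate
6 | (S)-4-benzyl-1,3-oxazolidin-2-one | O=C1N[C@@H](Cc2ccccc2)CO1 | starting material
7 | 2-(methoxymethoxy)acetic pivalic anhydride | COCOCC(=O)OC(=O)C(C)(C)C | intermediate
8 | (S)-4-benzyl-3-[2-(methoxymethoxy)acetyl]-1,3-oxazolidin-2-one | COCOCC(=O)N1[C@@H](Cc2ccccc2)COC1=O | intermediate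
9 | O-trimethylsilyl ether of aldol adduct 10 | C[Si](C)(C)O[C@H](c1ccccc1OCOC)[C@@H](OCOC)C(=O)N1[C@@H](Cc2ccccc2)COC1=O | intermediate
10 | (S)-4-benzyl-3-[(2R,3R)-3-hydroxy-2-(methoxymethoxy)-3-[2-(methoxymethoxy)phenyl]propanoyl]-1,3-oxazolidin-2-one | O[C@H](c1ccccc1OCOC)[C@@H](OCOC)C(=O)N1[C@@H](Cc2ccccc2)COC1=O | intermediate
11 | (1R,2S)-2-(methoxymethoxy)-1-[2-(methoxymethoxy)phenyl]propane-1,3-diol | O[C@H](c1ccccc1OCOC)[C@@H](OCOC)CO | intermediate
12 | (1R,2S)-2-(methoxymethoxy)-1-[2-(methoxymethoxy)phenyl]-3-[(triisopropylsilyl)oxy]propan-1-ol | O[C@H](c1ccccc1OCOC)[C@@H](OCOC)CO[Si](C(C)C)(C(C)C)C(C)C | intermediate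
13 | trichloroethylene | ClC=C(Cl)Cl | starting material
14 | dichloroacetylene | ClC#CCl | intermediate
15 | {[(2S,3R)-3-{[(E)-1,2-dichloroethenyl]oxy}-2-(methoxymethoxy)-3-[2-(methoxymethoxy)phenyl]propyl]oxy}triisopropylsilane | Cl/C=C(/Cl)O[C@H](c1ccccc1OCOC)[C@@H](OCOC)CO[Si](C(C)C)(C(C)C)C(C)C | intermediate
16 | prenyl bromide (1-bromo-3-methylbut-2-ene) | CC(C)=CCBr | starting material
17 | lithium alkynyl ether derived from 15 (lithium acetylide of the C2–O–ethynyl ether) | [Li]C#CO[C@H](c1ccccc1OCOC)[C@@H](OCOC)CO[Si](C(C)C)(C(C)C)C(C)C | intermediate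
18 | triisopropyl{[(2S,3R)-2-(methoxymethoxy)-3-[2-(methoxymethoxy)phenyl]-3-[(5-methylhex-4-en-1-yn-1-yl)oxy]propyl]oxy}silane | CC(C)=CCC#CO[C@H](c1ccccc1OCOC)[C@@H](OCOC)CO[Si](C(C)C)(C(C)C)C(C)C | intermediate
19 | (2S,3R)-2-(methoxymethoxy)-3-[2-(methoxymethoxy)phenyl]-3-[(5-methylhex-4-en-1-yn-1-yl)oxy]propan-1-ol | CC(C)=CCC#CO[C@H](c1ccccc1OCOC)[C@@H](OCOC)CO | intermediate
20 | (2R,3R)-2-(methoxymethoxy)-3-[2-(methoxymethoxy)phenyl]-3-[(5-methylhex-4-en-1-yn-1-yl)oxy]propanal | CC(C)=CCC#CO[C@H](c1ccccc1OCOC)[C@@H](OCOC)C=O | intermediate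
21 | tert-butyl vinyl ether | C=COC(C)(C)C | starting material
22 | 1,2-dibromoethyl tert-butyl ether | CC(C)(C)OC(Br)CBr | intermediate
23 | (Z)-1-bromo-2-tert-butoxyethene | CC(C)(C)O/C=C\Br | intermediate
24 | sodium tert-butoxyacetylide | [Na]C#COC(C)(C)C | intermediate
25 | tert-butoxyethyne | C#COC(C)(C)C | intermediate
26 | tert-butoxyethynyllithium | [Li]C#COC(C)(C)C | intermediate
27 | (4S,5R)-1-tert-butoxy-4-(methoxymethoxy)-5-[2-(methoxymethoxy)phenyl]-5-[(5-methylhex-4-en-1-yn-1-yl)oxy]pent-1-yn-3-ol, both C3 epimers | CC(C)=CCC#CO[C@H](c1ccccc1OCOC)[C@@H](OCOC)C(O)C#COC(C)(C)C | intermediate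
28 | (4R,5R)-1-tert-butoxy-4-(methoxymethoxy)-5-[2-(methoxymethoxy)phenyl]-5-[(5-methylhex-4-en-1-yn-1-yl)oxy]pent-1-yn-3-one | CC(C)=CCC#CO[C@H](c1ccccc1OCOC)[C@@H](OCOC)C(=O)C#COC(C)(C)C | intermediate
29 | chloroacetaldehyde dimethyl acetal (2-chloro-1,1-dimethoxyethane) | COC(CCl)OC | starting material
30 | sodium methoxyacetylide | [Na]C#COC | intermediate
31 | methoxyethyne | C#COC | intermediate
32 | 2-isopropoxy-4,4,5,5-tetramethyl-1,3,2-dioxaborolane | CC(C)OB1OC(C)(C)C(C)(C)O1 | starting material
33 | methoxyethynyllithium | [Li]C#COC | intermediate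
34 | lithium isopropoxy(methoxyethynyl)pinacolatoborate | [Li+].COC#C[B-]1(OC(C)C)OC(C)(C)C(C)(C)O1 | intermediate
35 | 2-(methoxyethynyl)-4,4,5,5-tetramethyl-1,3,2-dioxaborolane | COC#CB1OC(C)(C)C(C)(C)O1 | intermediate
36 | (2R,3R)-5-tert-butoxy-6-methoxy-3-(methoxymethoxy)-2-[2-(methoxymethoxy)phenyl]-8-(3-methylbut-2-en-1-yl)-7-(4,4,5,5-tetramethyl-1,3,2-dioxaborolan-2-yl)-2,3-dihydro-4H-chromen-4-one | COc1c(B3OC(C)(C)C(C)(C)O3)c(CC=C(C)C)c2c(c1OC(C)(C)C)C(=O)[C@H](OCOC)[C@@H](c1ccccc1OCOC)O2 | intermediate
37 | (2R,3R)-5-tert-butoxy-7-hydroxy-6-methoxy-3-(methoxymethoxy)-2-[2-(methoxymethoxy)phenyl]-8-(3-methylbut-2-en-1-yl)-2,3-dihydro-4H-chromen-4-one | COc1c(O)c(CC=C(C)C)c2c(c1OC(C)(C)C)C(=O)[C@H](OCOC)[C@@H](c1ccccc1OCOC)O2 | intermediate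
38 | floranol, (2R,3R)-3,5,7-trihydroxy-2-(2-hydroxyphenyl)-6-methoxy-8-(3-methylbut-2-en-1-yl)-2,3-dihydro-4H-chromen-4-one | COc1c(O)c(CC=C(C)C)c2c(c1O)C(=O)[C@H](O)[C@@H](c1ccccc1O)O2 | target

**Step count and risks**

Total step count: 20. Longest linear sequence: 15 steps (3 → 4 → 5 → 8 → 10 → 11 → 12 → 15 → 18 → 19 → 20 → 27 → 28 → 36 → 37 → 38).

The three steps most likely to fail are 18, 15 and 8.

Step 18 (the proposed new method) may fail in three ways: the alkynylboronate may insert in the reverse orientation, the diyne may oligomerise with itself, or the Lewis-acidic metal may ionise or rearrange the two ynol ethers before they couple. The fallback uses known reactions only and takes ring A from a symmetrical arene; it sets out from alcohol 12 and comes back to the route at 38. Commercial 2-methoxyresorcinol (COc1c(O)cccc1O) would be bis-protected with MOMCl and iPr2NEt to 2-methoxy-1,3-bis(methoxymethoxy)benzene F1. Sterically controlled Ir-catalysed C–H borylation (B2pin2, [Ir(OMe)(cod)]2, dtbpy) should give 2-[4-methoxy-3,5-bis(methoxymethoxy)phenyl]-4,4,5,5-tetramethyl-1,3,2-dioxaborolane F2, and CuBr2 in aqueous methanol should convert it into 5-bromo-2-methoxy-1,3-bis(methoxymethoxy)benzene F3. Pd-catalysed C–O coupling of F3 with 12 (RockPhos-type ligand, Cs2CO3, toluene, 90 °C) should give, with retention at the carbinol carbon, the aryl ether triisopropyl{[(2S,3R)-3-[4-methoxy-3,5-bis(methoxymethoxy)phenoxy]-2-(methoxymethoxy)-3-[2-(methoxymethoxy)phenyl]propyl]oxy}silane F4; its two positions ortho to the new ether oxygen are equivalent, so the later ring closure has no regiochemical choice. TBAF would free (2S,3R)-3-[4-methoxy-3,5-bis(methoxymethoxy)phenoxy]-2-(methoxymethoxy)-3-[2-(methoxymethoxy)phenyl]propan-1-ol F5, and TEMPO/PhI(OAc)2 in aqueous MeCN would oxidise it to (2R,3R)-3-[4-methoxy-3,5-bis(methoxymethoxy)phenoxy]-2-(methoxymethoxy)-3-[2-(methoxymethoxy)phenyl]propanoic acid F6. Activation as the mixed trifluoroacetic anhydride (TFAA, hindered pyridine base, CH2Cl2, 0 °C) should lead to intramolecular Friedel–Crafts acylation of the phloroglucinol-type ring and close ring C to (2R,3R)-6-methoxy-3,5,7-tris(methoxymethoxy)-2-[2-(methoxymethoxy)phenyl]chroman-4-one F7. HCl in MeOH would remove the four MOM groups to give (2R,3R)-3,5,7-trihydroxy-2-(2-hydroxyphenyl)-6-methoxychroman-4-one F8, and Friedel–Crafts prenylation at C8, the only free position of ring A (2-methylbut-3-en-2-ol, BF3·OEt2, dioxane), would then give 38.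

Step 15 may fail because the alkoxy ynone loses isobutene by a retro-ene process or takes up water at its β-carbon during oxidation and isolation, or because carbinol 27 rearranges (Meyer–Schuster) on the oxidant. The fallback moves the oxidation behind the ring construction; it sets out from 27 and comes back at 36. Carbinol 27 (both C3 epimers) would be submitted with 35 to the cyclotrimerisation conditions of step 18, which should give (2R,3S)-configured 5-tert-butoxy-6-methoxy-3-(methoxymethoxy)-2-[2-(methoxymethoxy)phenyl]-8-(3-methylbut-2-en-1-yl)-7-(4,4,5,5-tetramethyl-1,3,2-dioxaborolan-2-yl)chroman-4-ol F9 (both C4 epimers). This benzylic alcohol would then be oxidised with Dess–Martin periodinane or MnO2 to 36.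

Step 8 may fail because, under KH, the silyl group migrates from the primary oxygen to the benzylic alkoxide, so that the vinyl ether forms at the wrong oxygen. The fallback avoids the alkoxide altogether; it sets out from 12 and comes back at 18 (through 17). Alcohol 12 would be formylated with acetic formic anhydride and pyridine to (1R,2S)-2-(methoxymethoxy)-1-[2-(methoxymethoxy)phenyl]-3-[(triisopropylsilyl)oxy]propyl formate F10. PPh3 and CCl4 (THF, 60 °C) should convert the formyl carbonyl into the 2,2-dichlorovinyl ether {[(2S,3R)-3-[(2,2-dichloroethenyl)oxy]-2-(methoxymethoxy)-3-[2-(methoxymethoxy)phenyl]propyl]oxy}triisopropylsilane F11. n-BuLi (2 equiv) should then effect elimination and Li–Cl exchange to the lithium alkynyl ether 17, which prenyl bromide alkylates to 18 as in step 9.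

**Further compounds**

F1 | step 18 | 2-methoxy-1,3-bis(methoxymethoxy)benzene | COCOc1cccc(OCOC)c1OC
F2 | step 18 | 2-[4-methoxy-3,5-bis(methoxymethoxy)phenyl]-4,4,5,5-tetramethyl-1,3,2-dioxaborolane | COCOc1cc(B2OC(C)(C)C(C)(C)O2)cc(OCOC)c1OC
F3 | step 18 | 5-bromo-2-methoxy-1,3-bis(methoxymethoxy)benzene | COCOc1cc(Br)cc(OCOC)c1OC
F4 | step 18 | triisopropyl{[(2S,3R)-3-[4-methoxy-3,5-bis(methoxymethoxy)phenoxy]-2-(methoxymethoxy)-3-[2-(methoxymethoxy)phenyl]propyl]oxy}silane | COCOc1cc(O[C@H](c2ccccc2OCOC)[C@@H](OCOC)CO[Si](C(C)C)(C(C)C)C(C)C)cc(OCOC)c1OC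
F5 | step 18 | (2S,3R)-3-[4-methoxy-3,5-bis(methoxymethoxy)phenoxy]-2-(methoxymethoxy)-3-[2-(methoxymethoxy)phenyl]propan-1-ol | COCOc1cc(O[C@H](c2ccccc2OCOC)[C@@H](OCOC)CO)cc(OCOC)c1OC
F6 | step 18 | (2R,3R)-3-[4-methoxy-3,5-bis(methoxymethoxy)phenoxy]-2-(methoxymethoxy)-3-[2-(methoxymethoxy)phenyl]propanoic acid | COCOc1cc(O[C@H](c2ccccc2OCOC)[C@@H](OCOC)C(=O)O)cc(OCOC)c1OC
F7 | step 18 | (2R,3R)-6-methoxy-3,5,7-tris(methoxymethoxy)-2-[2-(methoxymethoxy)phenyl]chroman-4-one | COCOc1cc2O[C@H](c3ccccc3OCOC)[C@@H](OCOC)C(=O)c2c(OCOC)c1OC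
F8 | step 18 | (2R,3R)-3,5,7-trihydroxy-2-(2-hydroxyphenyl)-6-methoxychroman-4-one | COc1c(O)cc2O[C@H](c3ccccc3O)[C@@H](O)C(=O)c2c1O
F9 | step 15 | 5-tert-butoxy-6-methoxy-3-(methoxymethoxy)-2-[2-(methoxymethoxy)phenyl]-8-(3-methylbut-2-en-1-yl)-7-(4,4,5,5-tetramethyl-1,3,2-dioxaborolan-2-yl)chroman-4-ol, C2 and C3 as in 36, both C4 epimers | COc1c(B3OC(C)(C)C(C)(C)O3)c(CC=C(C)C)c2c(c1OC(C)(C)C)C(O)[C@H](OCOC)[C@@H](c1ccccc1OCOC)O2
F10 | step 8 | (1R,2S)-2-(methoxymethoxy)-1-[2-(methoxymethoxy)phenyl]-3-[(triisopropylsilyl)oxy]propyl formate | O=CO[C@H](c1ccccc1OCOC)[C@@H](OCOC)CO[Si](C(C)C)(C(C)C)C(C)C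
F11 | step 8 | {[(2S,3R)-3-[(2,2-dichloroethenyl)oxy]-2-(methoxymethoxy)-3-[2-(methoxymethoxy)phenyl]propyl]oxy}triisopropylsilane | ClC(Cl)=CO[C@H](c1ccccc1OCOC)[C@@H](OCOC)CO[Si](C(C)C)(C(C)C)C(C)C
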